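Assumption: azaphilone numbering is used (C1, O2, C3, C4, C4a, C5–C8, C8a; side chain C1'–C7'), and the SMILES is read as the 7R,8R cis-diol core carrying a (1'E,3'R,4'S,5'S) side chain.

**Retrosynthetic overview**
1. The C1'=C2' alkene comes from a lateral (vinylogous) aldol condensation of the 3-methyl group of protected core 15 with side-chain aldehyde 24; both acetonides are removed last.
2. Pyran ring (formed second): water displaces sulfinate at C1 and the enol oxygen closes 6-endo onto the C4≡C3 alkyne.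
3. Carbocycle (formed first, key step): a sulfonyl radical adds to the terminal alkyne of diynone 12, the C8a vinyl radical forms the C8a–C4a bond 6-endo on the ynone, and chlorine-atom transfer installs C5–Cl.
4. Diynone 12 comes from D-erythronolactone (C6–C8a; C8 from the pool, C7 by methylation on the cis-fused acetonide) and penta-1,3-diyne.
5. Aldehyde 24 comes from (R)-lactic acid (dioxolanone aldol) and (S)-2-methylbutanal.

**Route**

Step 1
Reactants: 1 D-erythronolactone
Product: 2 (3aR,6aR)-2,2-dimethyldihydrofuro[3,4-d][1,3]dioxol-4(3aH)-one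
Conditions: 2,2-dimethoxypropane, TsOH·H2O (cat.), acetone, rt
Reagents that add atoms: 2,2-dimethoxypropane (COC(C)(C)OC)
Why: Acid-catalysed acetonide formation (transketalisation) on the cis-diol gives the cis-fused bicyclic lactone whose ring fusion controls the next step; no new stereocentre.

Step 2
Reactants: 2 (3aR,6aR)-2,2-dimethyldihydrofuro[3,4-d][1,3]dioxol-4(3aH)-one
Product: 4 (3aR,6aR)-2,2,3a-trimethyldihydrofuro[3,4-d][1,3]dioxol-4(3aH)-one, via lithium enolate 3 (not isolated)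
Conditions: LiN(i-Pr)2, THF/DMPU, −78 °C; then MeI, −78 → −40 °C
Reagents that add atoms: iodomethane (CI)
Why: Lactone enolate alkylation in which the dioxolane can only remain cis-fused, so the methyl group enters on the exo face and the acetonide oxygen stays cis to O8, which sets C7 as R (loss of the β-oxygen is slowed because that C–O bond is held near the enolate plane).

Step 3
Reactants: 4 (3aR,6aR)-2,2,3a-trimethyldihydrofuro[3,4-d][1,3]dioxol-4(3aH)-one
Product: 5 (4R,5R)-5-(hydroxymethyl)-N-methoxy-N,2,2,4-tetramethyl-1,3-dioxolane-4-carboxamide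
Conditions: MeNH(OMe)·HCl (3 equiv), i-PrMgCl (6 equiv), THF, −20 → 0 °C; NH4Cl (aq); crude product used at once
Reagents that add atoms: N,O-dimethylhydroxylamine hydrochloride (CNOC.Cl)
Why: Weinreb aminolysis of the lactone by the chloromagnesium amide opens the ring without touching the stereocentres, and the crude hydroxy amide is oxidised immediately because it relactonises on acid or silica.

Step 4
Reactants: 5 (4R,5R)-5-(hydroxymethyl)-N-methoxy-N,2,2,4-tetramethyl-1,3-dioxolane-4-carboxamide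
Product: 6 (4R,5S)-5-formyl-N-methoxy-N,2,2,4-tetramethyl-1,3-dioxolane-4-carboxamide
Conditions: Dess–Martin periodinane, CH2Cl2, 0 °C → rt
Reagents that add atoms: none
Why: Dess–Martin oxidation stops at the aldehyde under non-basic conditions, so the cis-disposed α-alkoxy aldehyde centre (C8) is not epimerised.

Step 5
Reactants: 6 (4R,5S)-5-formyl-N-methoxy-N,2,2,4-tetramethyl-1,3-dioxolane-4-carboxamide
Product: 7 (4R,5R)-5-ethynyl-N-methoxy-N,2,2,4-tetramethyl-1,3-dioxolane-4-carboxamide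
Conditions: dimethyl (1-diazo-2-oxopropyl)phosphonate, K2CO3, MeOH, 0 °C, 2 h
Reagents that add atoms: dimethyl (1-diazo-2-oxopropyl)phosphonate (CC(=O)C(=[N+]=[N-])P(=O)(OC)OC)
Why: Seyferth–Gilbert homologation in the Ohira–Bestmann variant turns the aldehyde into the terminal alkyne C8a≡C1 under carbonate conditions that the Weinreb amide tolerates, with short contact at 0 °C to keep C8 from epimerising.

Step 6
Reactants: 8 1,4-dichlorobut-2-yne
Product: 10 penta-1,3-diyne, via sodium buta-1,3-diyn-1-ide 9 (not isolated)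
Conditions: NaNH2 (3 equiv), liquid NH3, −40 °C; then MeI (1 equiv); distilled into THF
Reagents that add atoms: iodomethane (CI)
Why: Double dehydrochlorination of the propargylic dichloride gives sodium butadiynide, which is C-methylated (acetylide alkylation) to the volatile diyne that is kept as a THF solution.

Step 7
Reactants: 7 (4R,5R)-5-ethynyl-N-methoxy-N,2,2,4-tetramethyl-1,3-dioxolane-4-carboxamide; 10 penta-1,3-diyne
Product: 12 1-[(4R,5R)-5-ethynyl-2,2,4-trimethyl-1,3-dioxolan-4-yl]hexa-2,4-diyn-1-one, via lithium penta-1,3-diyn-1-ide 11 (not isolated)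
Conditions: 10 (2.5 equiv), n-BuLi (2.4 equiv), THF, −78 °C; then 7, −78 → 0 °C; NH4Cl (aq)
Reagents that add atoms: none
Why: Weinreb ketone synthesis in which the lithium diynide adds once to the amide (stable chelated tetrahedral intermediate) and the conjugated diynone is released only on work-up.

Step 8
Reactants: 12 1-[(4R,5R)-5-ethynyl-2,2,4-trimethyl-1,3-dioxolan-4-yl]hexa-2,4-diyn-1-one
Product: 15 (7R,8R)-5-chloro-3,7-dimethyl-7,8-(isopropylidenedioxy)-7,8-dihydro-6H-isochromen-6-one, via vinyl sulfone 13 (not isolated), via hydroxymethylene dienone 14 (not isolated)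
Conditions: TsCl (1.2 equiv), [Cu(dap)2]Cl (1 mol %, dap = 2,9-bis(4-methoxyphenyl)-1,10-phenanthroline), degassed MeCN (0.01 M), 530 nm LED, rt; then K2CO3 (3 equiv), H2O, rt → 40 °C
Reagents that add atoms: 4-methylbenzenesulfonyl chloride (Cc1ccc(cc1)S(Cl)(=O)=O); water (O)
Why: Proposed new method: the photoexcited monovalent copper complex reduces TsCl to a sulfonyl radical that adds to the unhindered terminal alkyne carbon C1, the σ-vinyl radical at C8a attacks the ynone β-carbon C4a in a polarity-matched 6-endo-dig closure on the cis-fused dioxolane (5-exo attack at the α-carbon is electronically mismatched and would give a strained bis-alkylidene cyclopentanone), the α-keto vinyl radical at C5 is capped by chlorine transfer from the divalent copper chloride complex or from TsCl, and aqueous K2CO3 then displaces sulfinate at C1 by addition–elimination so that the enol oxygen closes the pyran by 6-endo oxa-Michael addition to the δ-alkyne carbon C3; the closest known reaction types are copper-photocatalysed chlorosulfonylation (atom-transfer radical addition) of alkynes and sulfonyl-radical cascade cyclisations of 1,6-diynes and 1,6-enynes, and no stereocentre is formed.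

Step 9
Reactants: 16 (S)-2-methylbutan-1-ol
Product: 17 (S)-2-methylbutanal
Conditions: TEMPO (1 mol %), KBr (10 mol %), NaOCl (aq, 1.1 equiv), NaHCO3 buffer, CH2Cl2/H2O, 0 °C; dried CH2Cl2 solution used directly
Reagents that add atoms: none
Why: Anelli oxidation (TEMPO/NaOCl) gives the α-chiral aldehyde at 0 °C without racemisation, and the solution is used directly because the aldehyde is volatile and configurationally labile.

Step 10
Reactants: 18 (R)-lactic acid
Product: 19 (2R,5R)-2-tert-butyl-5-methyl-1,3-dioxolan-4-one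
Conditions: t-BuCHO, TsOH·H2O (cat.), H2SO4 (cat.), pentane, reflux with water separation; recrystallisation (ether/pentane, −78 °C)
Reagents that add atoms: pivalaldehyde (CC(C)(C)C=O)
Why: Acid-catalysed acetalisation (Seebach dioxolanone, self-regeneration of stereocentres) gives mainly the cis acetal, purified by crystallisation, so the new acetal centre (2R) stores the chirality of the lactate.

Step 11
Reactants: 19 (2R,5R)-2-tert-butyl-5-methyl-1,3-dioxolan-4-one; 17 (S)-2-methylbutanal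
Product: 21 (2R,5S)-2-tert-butyl-5-[(1S,2S)-1-hydroxy-2-methylbutyl]-5-methyl-1,3-dioxolan-4-one, via lithium dioxolanone enolate 20 (not isolated)
Conditions: LiN(i-Pr)2, THF, −78 °C; then 17 (CH2Cl2 solution), −78 °C; NH4Cl (aq); chromatography
Reagents that add atoms: none
Why: Aldol addition of the Seebach enolate in which the aldehyde attacks anti to the tert-butyl group (sets the quaternary C3' by replacement of H with retention) through a Zimmerman–Traxler chair with the sec-butyl group equatorial, which gives the anti O/O relationship and sets C4' as S (minor C4' epimer removed by chromatography).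

Step 12
Reactants: 21 (2R,5S)-2-tert-butyl-5-[(1S,2S)-1-hydroxy-2-methylbutyl]-5-methyl-1,3-dioxolan-4-one
Product: 23 methyl (4S,5S)-5-[(2S)-butan-2-yl]-2,2,4-trimethyl-1,3-dioxolane-4-carboxylate, via dihydroxy methyl ester 22 (not isolated)
Conditions: HCl (cat.), MeOH, 50 °C; evaporation; then 2,2-dimethoxypropane, TsOH·H2O (cat.), acetone, rt
Reagents that add atoms: methanol (CO); 2,2-dimethoxypropane (COC(C)(C)OC)
Why: Acid methanolysis of the acetal-ester releases pivalaldehyde and the dihydroxy ester, and transketalisation then ties the tertiary/secondary diol as its acetonide without touching the stereocentres.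

Step 13
Reactants: 23 methyl (4S,5S)-5-[(2S)-butan-2-yl]-2,2,4-trimethyl-1,3-dioxolane-4-carboxylate
Product: 24 (4S,5S)-5-[(2S)-butan-2-yl]-2,2,4-trimethyl-1,3-dioxolane-4-carbaldehyde
Conditions: i-Bu2AlH (1.1 equiv), CH2Cl2, −78 °C; aqueous potassium sodium tartrate work-up
Reagents that add atoms: none
Why: Partial reduction of the α-alkoxy ester with i-Bu2AlH stops at the aldehyde through the chelated aluminium hemiacetal, and the product has no α-hydrogen and cannot epimerise.

Step 14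
Reactants: 15 (7R,8R)-5-chloro-3,7-dimethyl-7,8-(isopropylidenedioxy)-7,8-dihydro-6H-isochromen-6-one; 24 (4S,5S)-5-[(2S)-butan-2-yl]-2,2,4-trimethyl-1,3-dioxolane-4-carbaldehyde
Product: 28 (7R,8R)-3-[(E)-2-{(4R,5S)-5-[(2S)-butan-2-yl]-2,2,4-trimethyl-1,3-dioxolan-4-yl}ethenyl]-5-chloro-7-methyl-7,8-(isopropylidenedioxy)-7,8-dihydro-6H-isochromen-6-one, via lithium trienolate 25 (not isolated), via lithium aldolate 26 (not isolated), via mesylate 27 (not isolated)
Conditions: LiN(SiMe3)2 (1.05 equiv), THF, −78 °C; then 24; then MsCl, −78 → 0 °C; then DBU, rt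
Reagents that add atoms: none
Why: Vinylogous (lateral) aldol condensation in which the 3-methyl group of the pyranylidene ketone is deprotonated to the extended enolate, this attacks the non-enolisable aldehyde through its exocyclic terminus (as in lateral condensations of 2-methyl-4-pyranones), and E1cB elimination of the mesylate gives the conjugated E-alkene under thermodynamic control.

Step 15
Reactants: 28 (7R,8R)-3-[(E)-2-{(4R,5S)-5-[(2S)-butan-2-yl]-2,2,4-trimethyl-1,3-dioxolan-4-yl}ethenyl]-5-chloro-7-methyl-7,8-(isopropylidenedioxy)-7,8-dihydro-6H-isochromen-6-one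
Product: 29 (7R,8R)-5-chloro-3-[(1E,3R,4S,5S)-3,4-dihydroxy-3,5-dimethylhept-1-en-1-yl]-7,8-dihydroxy-7-methyl-7,8-dihydro-6H-isochromen-6-one
Conditions: AcOH/H2O (4:1), 40 °C
Reagents that add atoms: none
Why: Mild acid hydrolysis of both acetonides cleaves only the ketal C–O bonds, so the C–O bonds at C7, C8, C3' and C4' and all five stereocentres are untouched and the tetraol target is released.

**Compound list**
1 | D-erythronolactone, (3R,4R)-3,4-dihydroxyoxolan-2-one | O=C1[C@H](O)[C@H](O)CO1 | starting material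
2 | (3aR,6aR)-2,2-dimethyldihydrofuro[3,4-d][1,3]dioxol-4(3aH)-one | O=C1[C@@H]2OC(C)(C)O[C@@H]2CO1 | intermediate
3 | lithium (6aR)-2,2-dimethyl-6,6a-dihydrofuro[3,4-d][1,3]dioxol-4-olate (lithium enolate of 2) | [Li+].[O-]C1=C2OC(C)(C)O[C@@H]2CO1 | intermediate
4 | (3aR,6aR)-2,2,3a-trimethyldihydrofuro[3,4-d][1,3]dioxol-4(3aH)-one | O=C1[C@]2(C)OC(C)(C)O[C@@H]2CO1 | intermediate
5 | (4R,5R)-5-(hydroxymethyl)-N-methoxy-N,2,2,4-tetramethyl-1,3-dioxolane-4-carboxamide | CON(C)C(=O)[C@]1(C)OC(C)(C)O[C@@H]1CO | intermediate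
6 | (4R,5S)-5-formyl-N-methoxy-N,2,2,4-tetramethyl-1,3-dioxolane-4-carboxamide | CON(C)C(=O)[C@]1(C)OC(C)(C)O[C@@H]1C=O | intermediate
7 | (4R,5R)-5-ethynyl-N-methoxy-N,2,2,4-tetramethyl-1,3-dioxolane-4-carboxamide | CON(C)C(=O)[C@]1(C)OC(C)(C)O[C@@H]1C#C | intermediate
8 | 1,4-dichlorobut-2-yne | ClCC#CCCl | starting material
9 | sodium buta-1,3-diyn-1-ide | [Na+].[C-]#CC#C | intermediate
10 | penta-1,3-diyne | CC#CC#C | intermediate
11 | lithium penta-1,3-diyn-1-ide | [Li+].[C-]#CC#CC | intermediate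
12 | 1-[(4R,5R)-5-ethynyl-2,2,4-trimethyl-1,3-dioxolan-4-yl]hexa-2,4-diyn-1-one | CC#CC#CC(=O)[C@]1(C)OC(C)(C)O[C@@H]1C#C | intermediate
13 | (3aR,7aR)-5-chloro-2,2,3a-trimethyl-7-[(4-methylbenzenesulfonyl)methylidene]-6-(prop-1-yn-1-yl)-7,7a-dihydro-1,3-benzodioxol-4(3aH)-one (sulfonyl anti to C4a) | CC#CC1=C(Cl)C(=O)[C@]2(C)OC(C)(C)O[C@@H]2/C1=C\S(=O)(=O)c1ccc(C)cc1 | intermediate
14 | (3aR,7aR)-5-chloro-7-(hydroxymethylidene)-2,2,3a-trimethyl-6-(prop-1-yn-1-yl)-7,7a-dihydro-1,3-benzodioxol-4(3aH)-one | CC#CC1=C(Cl)C(=O)[C@]2(C)OC(C)(C)O[C@@H]2C1=CO | intermediate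
15 | (7R,8R)-5-chloro-3,7-dimethyl-7,8-(isopropylidenedioxy)-7,8-dihydro-6H-isochromen-6-one | CC1=CC2=C(Cl)C(=O)[C@]3(C)OC(C)(C)O[C@@H]3C2=CO1 | intermediate
16 | (S)-2-methylbutan-1-ol | CC[C@H](C)CO | starting material
17 | (S)-2-methylbutanal | CC[C@H](C)C=O | intermediate
18 | (R)-lactic acid | C[C@@H](O)C(=O)O | starting material
19 | (2R,5R)-2-tert-butyl-5-methyl-1,3-dioxolan-4-one (cis) | C[C@H]1O[C@@H](C(C)(C)C)OC1=O | intermediate
20 | lithium (2R)-2-tert-butyl-5-methyl-2H-1,3-dioxol-4-olate (lithium enolate of 19) | CC1=C([O-])O[C@H](C(C)(C)C)O1.[Li+] | intermediate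
21 | (2R,5S)-2-tert-butyl-5-[(1S,2S)-1-hydroxy-2-methylbutyl]-5-methyl-1,3-dioxolan-4-one | CC[C@H](C)[C@H](O)[C@]1(C)O[C@@H](C(C)(C)C)OC1=O | intermediate
22 | methyl (2S,3S,4S)-2,3-dihydroxy-2,4-dimethylhexanoate | CC[C@H](C)[C@H](O)[C@](C)(O)C(=O)OC | intermediate
23 | methyl (4S,5S)-5-[(2S)-butan-2-yl]-2,2,4-trimethyl-1,3-dioxolane-4-carboxylate | CC[C@H](C)[C@@H]1OC(C)(C)O[C@]1(C)C(=O)OC | intermediate
24 | (4S,5S)-5-[(2S)-butan-2-yl]-2,2,4-trimethyl-1,3-dioxolane-4-carbaldehyde | CC[C@H](C)[C@@H]1OC(C)(C)O[C@]1(C)C=O | intermediate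
25 | lithium trienolate of 15 (3-methylidene-3H-isochromen-6-olate form) | [Li+].C=C1C=C2C(Cl)=C([O-])[C@]3(C)OC(C)(C)O[C@@H]3C2=CO1 | intermediate
26 | lithium aldolate from 25 and 24 (C2' alkoxide, epimer mixture at C2') | [Li+].CC[C@H](C)[C@@H]1OC(C)(C)O[C@]1(C)C([O-])CC1=CC2=C(Cl)C(=O)[C@]3(C)OC(C)(C)O[C@@H]3C2=CO1 | intermediate
27 | C2' methanesulfonate of the aldol adduct (epimer mixture at C2') | CC[C@H](C)[C@@H]1OC(C)(C)O[C@]1(C)C(OS(C)(=O)=O)CC1=CC2=C(Cl)C(=O)[C@]3(C)OC(C)(C)O[C@@H]3C2=CO1 | intermediate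
28 | (7R,8R)-3-[(E)-2-{(4R,5S)-5-[(2S)-butan-2-yl]-2,2,4-trimethyl-1,3-dioxolan-4-yl}ethenyl]-5-chloro-7-methyl-7,8-(isopropylidenedioxy)-7,8-dihydro-6H-isochromen-6-one | CC[C@H](C)[C@@H]1OC(C)(C)O[C@]1(C)/C=C/C1=CC2=C(Cl)C(=O)[C@]3(C)OC(C)(C)O[C@@H]3C2=CO1 | intermediate
29 | (7R,8R)-5-chloro-3-[(1E,3R,4S,5S)-3,4-dihydroxy-3,5-dimethylhept-1-en-1-yl]-7,8-dihydroxy-7-methyl-7,8-dihydro-6H-isochromen-6-one (CNP0133971.4) | CC[C@H](C)[C@H](O)[C@](C)(O)/C=C/C1=CC2=C(Cl)C(=O)[C@](C)(O)[C@H](O)C2=CO1 | target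

**Step count**
Total: 15 steps. Longest linear sequence: 9 steps (1 → 2 → 4 → 5 → 6 → 7 → 12 → 15 → 28 → 29, i.e. steps 1, 2, 3, 4, 5, 7, 8, 14, 15).

**Three steps most likely to fail, with fallbacks**

Step 2 (the enolate of 2 may expel the β-oxygen before it is methylated). The fallback avoids a free enolate. It sets out from 2: soft enolisation (t-BuMe2SiOTf, Et3N, CH2Cl2) gives the silyl ketene acetal F1. Lewis-acid alkylation with chloromethyl phenyl sulfide (ZnBr2 cat.) on the exo face gives the 3a-(phenylsulfanylmethyl) lactone F2. Reductive desulfurisation with nickel boride (NiCl2·6H2O, NaBH4, MeOH, 0 °C) turns the CH2SPh group into the methyl group and rejoins the route at 4.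

Step 8 (the C8a vinyl radical may close 5-exo, abstract hydrogen from an acetonide methyl, or pick up chlorine before it cyclises). The fallback builds the carbocycle from a primary alkyl radical and adds C1 and chlorine afterwards. It sets out from 4:
- Ring-opening at the O–CH2 carbon with PhSeNa ((PhSe)2, NaBH4, DMF, 110 °C) gives the selenide acid F3.
- Amide coupling (MeNH(OMe)·HCl, EDC·HCl, Et3N) gives the selenide Weinreb amide F4, and lithium penta-1,3-diyn-1-ide 11 converts it into the selenide diynone F5.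
- Bu3SnH/AIBN (slow addition, benzene, 80 °C) closes the ring 6-endo on the ynone β-carbon to the 3-propynylcyclohexenone F6.
- Formylation at C8a (LiN(SiMe3)2, HCO2Et) gives the hydroxymethylene enone F7, which cyclises (AgOTf cat.) to the des-chloro pyran F8.
- NCS in MeCN chlorinates C5 and rejoins the route at 15.

Step 14 (the extended enolate of 15 may react at C5 or C4, or the hindered aldehyde may undergo retro-aldol). The fallback brings the side chain in before the key step, so no late C–C bond is needed. It sets out from 24 and uses 7: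
- Takai olefination of 24 (CrCl2, CHI3, THF) gives the E-vinyl iodide F9.
- Sonogashira coupling with buta-1,3-diynyl(trimethyl)silane (Pd(PPh3)4, CuI, i-Pr2NH) gives the silyl enediyne F10, and K2CO3/MeOH gives the terminal enediyne F11.
- Its lithium acetylide (n-BuLi, THF, −78 °C) is acylated by Weinreb amide 7 to the side-chain diynone F12.
- The conditions of step 8 then lead through the vinyl sulfone F13 and the hydroxymethylene dienone F14, neither isolated, and rejoin the route at 28.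

Further compounds
F1 | step 2 | tert-butyl{[(6aR)-2,2-dimethyl-6,6a-dihydrofuro[3,4-d][1,3]dioxol-4-yl]oxy}dimethylsilane (silyl ketene acetal) | CC(C)(C)[Si](C)(C)OC1=C2OC(C)(C)O[C@@H]2CO1
F2 | step 2 | (3aR,6aR)-2,2-dimethyl-3a-[(phenylsulfanyl)methyl]dihydrofuro[3,4-d][1,3]dioxol-4(3aH)-one | O=C1[C@]2(CSc3ccccc3)OC(C)(C)O[C@@H]2CO1
F3 | step 8 | (4R,5S)-2,2,4-trimethyl-5-[(phenylselanyl)methyl]-1,3-dioxolane-4-carboxylic acid | OC(=O)[C@]1(C)OC(C)(C)O[C@@H]1C[Se]c1ccccc1
F4 | step 8 | (4R,5S)-N-methoxy-N,2,2,4-tetramethyl-5-[(phenylselanyl)methyl]-1,3-dioxolane-4-carboxamide | CON(C)C(=O)[C@]1(C)OC(C)(C)O[C@@H]1C[Se]c1ccccc1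
F5 | step 8 | 1-{(4R,5S)-2,2,4-trimethyl-5-[(phenylselanyl)methyl]-1,3-dioxolan-4-yl}hexa-2,4-diyn-1-one | CC#CC#CC(=O)[C@]1(C)OC(C)(C)O[C@@H]1C[Se]c1ccccc1
F6 | step 8 | (3aR,7aR)-2,2,3a-trimethyl-6-(prop-1-yn-1-yl)-7,7a-dihydro-1,3-benzodioxol-4(3aH)-one | CC#CC1=CC(=O)[C@]2(C)OC(C)(C)O[C@@H]2C1
F7 | step 8 | (3aR,7aR)-7-(hydroxymethylidene)-2,2,3a-trimethyl-6-(prop-1-yn-1-yl)-7,7a-dihydro-1,3-benzodioxol-4(3aH)-one | CC#CC1=CC(=O)[C@]2(C)OC(C)(C)O[C@@H]2C1=CO
F8 | step 8 | (7R,8R)-3,7-dimethyl-7,8-(isopropylidenedioxy)-7,8-dihydro-6H-isochromen-6-one | CC1=CC2=CC(=O)[C@]3(C)OC(C)(C)O[C@@H]3C2=CO1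
F9 | step 14 | (4R,5S)-5-[(2S)-butan-2-yl]-4-[(E)-2-iodoethenyl]-2,2,4-trimethyl-1,3-dioxolane | CC[C@H](C)[C@@H]1OC(C)(C)O[C@]1(C)/C=C/I
F10 | step 14 | {(E)-6-[(4R,5S)-5-[(2S)-butan-2-yl]-2,2,4-trimethyl-1,3-dioxolan-4-yl]hex-5-ene-1,3-diyn-1-yl}trimethylsilane | CC[C@H](C)[C@@H]1OC(C)(C)O[C@]1(C)/C=C/C#CC#C[Si](C)(C)C
F11 | step 14 | (4R,5S)-5-[(2S)-butan-2-yl]-4-[(E)-hex-1-ene-3,5-diyn-1-yl]-2,2,4-trimethyl-1,3-dioxolane | CC[C@H](C)[C@@H]1OC(C)(C)O[C@]1(C)/C=C/C#CC#C
F12 | step 14 | (E)-7-{(4R,5S)-5-[(2S)-butan-2-yl]-2,2,4-trimethyl-1,3-dioxolan-4-yl}-1-[(4R,5R)-5-ethynyl-2,2,4-trimethyl-1,3-dioxolan-4-yl]hept-6-ene-2,4-diyn-1-one | CC[C@H](C)[C@@H]1OC(C)(C)O[C@]1(C)/C=C/C#CC#CC(=O)[C@]2(C)OC(C)(C)O[C@@H]2C#C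
F13 | step 14 | (3aR,7aR)-6-[(E)-4-{(4R,5S)-5-[(2S)-butan-2-yl]-2,2,4-trimethyl-1,3-dioxolan-4-yl}but-3-en-1-yn-1-yl]-5-chloro-2,2,3a-trimethyl-7-[(4-methylbenzenesulfonyl)methylidene]-7,7a-dihydro-1,3-benzodioxol-4(3aH)-one | CC[C@H](C)[C@@H]1OC(C)(C)O[C@]1(C)/C=C/C#CC1=C(Cl)C(=O)[C@]2(C)OC(C)(C)O[C@@H]2/C1=C\S(=O)(=O)c1ccc(C)cc1
F14 | step 14 | (3aR,7aR)-6-[(E)-4-{(4R,5S)-5-[(2S)-butan-2-yl]-2,2,4-trimethyl-1,3-dioxolan-4-yl}but-3-en-1-yn-1-yl]-5-chloro-7-(hydroxymethylidene)-2,2,3a-trimethyl-7,7a-dihydro-1,3-benzodioxol-4(3aH)-one | CC[C@H](C)[C@@H]1OC(C)(C)O[C@]1(C)/C=C/C#CC1=C(Cl)C(=O)[C@]2(C)OC(C)(C)O[C@@H]2C1=CO
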